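**The leftover.** The peaks of Wednesday's and Thursday's runs don't add up to the starting material charged: at the last reading, side product B, target, side product A and starting material leave 1.80 % of the charge unaccounted for on Wednesday and 6.20 % on Thursday. The flasks now asked about differ in protic impurity.

the same everywhere: starting material 0.050 M
- Wednesday's: reagent 0.075 M; protic impurity 0.98 mM; run made earlier
- Thursday's: reagent 0.075 M; protic impurity 2.9 mM; run made earlier
- south-east: reagent 0.0750 M; protic impurity 2.00 mM; time 15 h
- west: reagent 0.0750 M; protic impurity 4.00 mM; time 15 h
- north-east: reagent 0.0750 M; protic impurity 1.00 mM; time 15 h

| run | time / h | side product B / % | target / % | starting material / % | side product A / % |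
|---|---|---|---|---|---|
| Wednesday's | 1.50 | 38.5 | 30.3 | 10.8 | 17.6 |
| Wednesday's | 3.00 | 46.7 | 30.2 | 1.7 | 18.4 |
| Wednesday's | 5.00 | 48.4 | 31.0 | 0 | 18.9 |
| Wednesday's | 6.00 | 48.6 | 31.3 | 0.1 | 19.0 |
| Wednesday's | 8.00 | 48.7 | 30.9 | 0 | 18.6 |
| Thursday's | 0.667 | 21.5 | 27.0 | 31.7 | 14.7 |
| Thursday's | 2.00 | 40.1 | 30.7 | 6.0 | 17.5 |
| Thursday's | 4.00 | 44.1 | 31.0 | 0.5 | 18.4 |
| Thursday's | 5.00 | 44.8 | 30.9 | 0.4 | 18.1 |
| Thursday's | 8.00 | 44.9 | 30.7 | 0 | 18.2 |

(scatter of a reading: 0.3 percentage points)

- in percentages every species weighs as the starting material in it: one side product B counts as two

1. which of these there is most of at the end, counted by the starting material in it, south-east (side product A / starting material / target / side product B)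
2. which of these there is most of at the end, counted by the starting material in it, west (side product A / starting material / target / side product B)
3. which of these there is most of at the end, counted by the starting material in it, north-east (side product A / starting material / target / side product B)
4. how much there is at the end of the one of these that leads, in percent of the starting material charged: south-east
5. how much there is at the end of the one of these that leads, in percent of the starting material charged: west
6. how much there is at the end of the one of these that leads, in percent of the starting material charged: north-east

**The toll.** Protic impurity charged over starting material charged, in equivalents, is 1.96 % for Wednesday's run and 5.80 % for Thursday's. These ratios stand beside the gaps, given a scatter of 0.3 percentage points on each reading, as they should if each impurity molecule removes one starting material from the listed peaks. Call this ratio the impurity toll, a fraction of the charge; in west it is 8.00 %.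

**Who pays.** From Wednesday's run to Thursday's the toll rises by 3.8 points and side product B falls by 3.8 points, while target moves by 0.2 points and side product A by 0.4 points. So side product B plus toll reads 50.7 % and 50.7 %. Wednesday's starting material reads 0 % at 8.00 h, and side product B moves from 48.6 % to 48.7 % over the last interval, so 15 h is taken as the plateau.

**The reckoning.** Subtracting each toll from the mean sum, 50.7 %, gives side product B at 46.7 % in south-east, 42.7 % in west and 48.7 % in north-east, each more than target's last reading of 30.9 % on Wednesday. West's toll is higher than Thursday's, so the west figure is an extrapolation.

**The forecast.** The forecast gives the same figures, 46.7 %, 42.7 % and 48.7 %, with side product B ahead in south-east, side product B in west and side product B in north-east, on “roughly one starting material destroyed per impurity molecule”.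

**The flask.** Side product B leads with 46.8 % in south-east, 43.5 % in west and 48.5 % in north-east.

    starting material + reagent → target (k = 0.300 M⁻¹ min⁻¹)
    starting material + target → side product B (k = 0.550 M⁻¹ min⁻¹)
    starting material + protic impurity → quenched substrate (k = 1.60 M⁻¹ min⁻¹)
    starting material + 2 reagent → side product A (k = 2.00 M⁻² min⁻¹)

**The toll paid.** In north-east, protic impurity has a half-life of 0.144 h with starting material held at its charge, shorter than the 0.51 h of starting material by the making of target alone, the other concentrations held as charged. Side product B in west stands 0.80 points above the reckoning; west ends with 7.56 % quenched substrate against its toll of 8.00 %, and the 5.5 % of its own charge of protic impurity still unbound is worth 0.440 % of the starting material charged. The neighbour of west charged with 0.085 M of starting material has a toll of 4.71 % and ends with 4.70 % quenched substrate.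

(The data are calculated for an exercise; the scatter is artificial.)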